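The trap is to reckon [D] from the charges. Q is the limiting reagent in red and stands in excess in amber, so the charges promise amber no D at all, but the reading comes at 2.0 min, long before the flask has finished.

| setting | dawn | autumn | amber | violet | blue | teal | red |
|---|---|---|---|---|---|---|---|
| Z | 5.1 mM | 34 mM | 10 mM | 15 mM | 25 mM | 30 mM | 50 mM |
| Q | 18 mM | 18 mM | 18.0 mM | 18.0 mM | 18.0 mM | 18.0 mM | 18.0 mM |
| L | 46 µM | 46 µM | 46 µM | 46 µM | 46 µM | 46 µM | 46 µM |
| X | 20 µM | 20 µM | 20 µM | 20 µM | 20 µM | 20 µM | 20 µM |
| remark | run made earlier | run made earlier |  |  |  |  |  |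
| time |  |  | 2.0 min | 2.0 min | 2.0 min | 2.0 min | 2.0 min |

- dawn (time / s: D / %, G / %, Z / %): 10.0: 14.9, 0.1, 85.9; 15.0: 18.3, 3.4, 77.4; 30.0: 26.7, 9.0, 60.6; 50.0: 33.1, 19.4, 40.9; 60.0: 34.4, 23.0, 36.0; 80.0: 33.8, 33.6, 27.7
- autumn (time / s: D / %, G / %, Z / %): 10.0: 12.8, 0.7, 84.4; 12.0: 16.1, 0.6, 83.5; 20.0: 22.9, 2.8, 71.0; 30.0: 33.0, 7.1, 60.3; 50.0: 42.1, 11.7, 44.8; 80.0: 48.0, 20.1, 29.4

(scatter of a reading: 1 percentage point)

- on the list of suspects stand: Z + L -> L + D; G + L <-> E + L; Q + J -> X + G; X + D <-> J
- "hardly changes" means that all values lie within two and a half points (for a concentration: within two and a half percent of the largest)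

- [D] at the end for amber, violet, blue, teal, red, in this order
- the shape of the row from first to last (rises all the way / falls all the way / hardly changes / rises, then falls / falls, then rises)

So turn the question round and ask what a falling row needs. Let C be the Z charged, f the fraction of Z converted and S the Q spent, in mM. Each G or E has cost one Q, and J holds at most 20 µM of D, so you may write

[D] = f·C − S

Dawn and autumn keep 60.6 % and 60.3 % of their Z at 30.0 s. The loss of Z is therefore pseudo-first-order, with k = 0.0167 s⁻¹, and f does not move with C: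

f = 1 − exp(−k·t) = 86.5 % at 2.0 min

The balance gives S at 80.0 s as 1.96 mM in dawn and 7.68 mM in autumn. From these comes the marginal drain m, the Q spent per extra mM of Z charged:

m = ΔS/ΔC = 0.198

A falling row needs m above f. At that same hour autumn has converted 70.6 %, far above m. Carrying m forward to 2.0 min, my own reckoning for the climb from amber to red is

(f − m)·ΔC = 26.7 mM

The forecast gives 3.4 mM, 5.9 mM, 12 mM, 15.4 mM and 30.7 mM, a row that rises all the way, and says of Q “so it never runs out”.

The flask gives 3.16 mM, 5.54 mM, 11.6 mM, 15.0 mM and 30.3 mM: the row rises all the way. Z left is 13.9 % in amber and 13.9 % in red, and Q left is 70 % in amber and 29 % in red.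

    Z + L → L + D (k = 357 M⁻¹ s⁻¹)
    G + L ⇌ E + L, rate k2*[L]*[G] forward; the back reaction follows from the equilibrium constant (K = 0.300, k = 196 M⁻¹ s⁻¹)
    Q + J → X + G (k = 901 M⁻¹ s⁻¹)
    X + D ⇌ J (K = 81.0 M⁻¹, k = 4840 M⁻¹ s⁻¹)

Those Q figures put m at 0.182 from amber to red, where [D] climbs 27.1 mM. On the step from blue to teal, f and m give 3.34 mM, and the flasks show 3.40 mM. Part of red's height comes from the falling level of Q: with Q held at its charge, red ends at 22.6 mM instead of 30.3 mM.

(The readings stem from a simulated flask with constants of no real substance; scatter was added.)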